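**Plan**

- Ring atoms are called C1 (CH with the aroyl group), C2 (CH with the prenyl group), C3 (C–CH3), C4 (=CH), C5 (CH2) and C6 (CH–Ph). The retrosynthesis cuts C1–C2 and reconnects C1 to C4, giving a cyclobutane C1–C6–C5–C4 that carries on C4 an alkoxide and the C3(Me)=C2 alkenyl group.
- Enabling feature: the C3=C4 double bond lies γ,δ to the aryl ketone on C1, so the cyclohex-3-enyl ketone is the formal 1,3-shift product of a 2-aroyl-1-alkenylcyclobutane. With O⁻ on C4 the shift runs as retro-aldol (C1 leaves as the ketone enolate) followed by Michael closure at C2.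
- Forward order: chromene ring first (aldehyde fragment); cyclobutane from 3-phenylcyclobutanone by aldol and alkenyllithium addition; ring expansion to the cyclohexene; the helper oxygen at C4 leaves as a triflate, replaced by hydrogen.
- Stereochemistry: C6 from enantiotopic deprotonation of the prochiral cyclobutanone; C1 and C2 from the endo, metal-bridged Michael closure relative to C6; the E alkene from syn-hydrozirconation. The other centres of the cyclobutane are erased.

Key step: step 8

Remark: 2,6-dihydroxy-4-methoxybenzaldehyde is taken as a catalogue compound.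
Remark: the lithium amide of step 5 is used as a single enantiomer; its sense of enantiotopic selection is not asserted.

**Step 1**
Reactants: 1 2,6-dihydroxy-4-methoxybenzaldehyde; 2 3-methylbut-2-enal
Product: 3 7-hydroxy-5-methoxy-2,2-dimethyl-2H-chromene-8-carbaldehyde
Conditions: ethylenediammonium diacetate (10 mol %), toluene, reflux
Reagents that add atoms: none
Why: Amine-catalysed Knoevenagel-type condensation of the enal at the ring CH between OH and OMe, then oxa-6π electrocyclization (phenol chromenylation), should give the 2,2-dimethylchromene; the two ortho positions of the symmetric aldehyde are equivalent and the second OH stays hydrogen-bonded to the formyl group, so one mono-chromene is expected.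

**Step 2**
Reactants: 3 7-hydroxy-5-methoxy-2,2-dimethyl-2H-chromene-8-carbaldehyde
Product: 4 5-methoxy-2,2-dimethyl-7-(prop-2-en-1-yloxy)-2H-chromene-8-carbaldehyde
Conditions: allyl bromide, K2CO3, DMF, 50 °C
Reagents that add atoms: allyl bromide, C=CCBr
Why: Williamson etherification of the phenoxide; the allyl ether should survive the organolithium, oxidation and amide-base steps and leaves in step 9 under the palladium/formate system that also reduces the triflate.

**Step 3**
Reactants: 5 1-bromo-3-methylbut-2-ene; 6 prop-1-yn-1-ylmagnesium bromide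
Product: 7 6-methylhept-5-en-2-yne
Conditions: CuBr·SMe2 (5 mol %), THF, 0 °C to rt
Reagents that add atoms: none
Why: Copper-catalysed SN2 coupling of an alkynyl Grignard reagent with a primary allylic bromide at its unhindered carbon should give the skipped enyne.

**Step 4**
Reactants: 7 6-methylhept-5-en-2-yne
Product: 9 (2E)-2-iodo-6-methylhepta-2,5-diene, via alkenylzirconocene chloride 8 (not isolated)
Conditions: Cp2Zr(H)Cl (1.5 equiv), THF, 45 °C; then I2, 0 °C
Reagents that add atoms: iodine, II
Why: Syn-hydrozirconation of the internal alkyne (the trisubstituted alkene is inert), with equilibration placing zirconium on the methyl-bearing carbon, then iodinolysis of the C–Zr bond with retention, fixes the geometry in which iodine is trans to the CH2 group.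

**Step 5**
Reactants: 10 3-phenylcyclobutan-1-one
Product: 11 trimethyl{[(3R)-3-phenylcyclobut-1-en-1-yl]oxy}silane
Conditions: C2-symmetric bis(1-phenylethyl)amine (the antipode that gives 11), n-BuLi, Me3SiCl (internal quench), THF, −100 °C
Reagents that add atoms: chlorotrimethylsilane, C[Si](C)(C)Cl
Why: Enantiotopic-group-selective deprotonation of the prochiral cyclobutanone by a C2-symmetric chiral lithium amide with in situ silylation (chiral-base desymmetrization) turns the phenyl-bearing carbon into the R stereocentre that becomes C6.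

**Step 6**
Reactants: 11 trimethyl{[(3R)-3-phenylcyclobut-1-en-1-yl]oxy}silane; 4 5-methoxy-2,2-dimethyl-7-(prop-2-en-1-yloxy)-2H-chromene-8-carbaldehyde; 9 (2E)-2-iodo-6-methylhepta-2,5-diene
Product: 15 (1R,2R,3R)-2-{hydroxy[5-methoxy-2,2-dimethyl-7-(prop-2-en-1-yloxy)-2H-chromen-8-yl]methyl}-1-[(2E)-6-methylhepta-2,5-dien-2-yl]-3-phenylcyclobutan-1-ol (both epimers at the CH–OH carbon), via lithium enolate 12 (not isolated), via lithium aldolate 13 (not isolated), via alkenyllithium 14 (not isolated)
Conditions: 11, MeLi (1.0 equiv), THF, 0 °C; 4, −78 °C; then 14 (from 9, t-BuLi 2 equiv, Et2O, −78 °C), −78 °C; aq NH4Cl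
Reagents that add atoms: none
Why: MeLi frees the lithium enolate (Stork cleavage of the silyl enol ether), whose aldol addition to the aldehyde should occur on the ring face opposite to phenyl, and the aldolate, masked as its own alkoxide, then takes up the alkenyllithium (iodine–lithium exchange with retention of alkene geometry) by 1,2-addition to the cyclobutanone carbonyl anti to the neighbouring side chain; the two carbinol centres and the side-chain-bearing ring carbon are erased in steps 7 and 8.

**Step 7**
Reactants: 15 the diol of step 6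
Product: 16 [(1S,2R,4R)-2-hydroxy-2-[(2E)-6-methylhepta-2,5-dien-2-yl]-4-phenylcyclobutyl][5-methoxy-2,2-dimethyl-7-(prop-2-en-1-yloxy)-2H-chromen-8-yl]methanone
Conditions: Dess–Martin periodinane, NaHCO3, CH2Cl2, 0 °C
Reagents that add atoms: none
Why: Dess–Martin oxidation converts the secondary benzylic alcohol into the aryl ketone, the tertiary allylic cyclobutanol cannot be oxidized, and the bicarbonate buffer should prevent premature retro-aldol opening.

**Step 8**
Reactants: 16 the 2-aroyl-1-alkenylcyclobutanol of step 7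
Product: 20 (3S,4S,5R)-4-{[5-methoxy-2,2-dimethyl-7-(prop-2-en-1-yloxy)-2H-chromen-8-yl]carbonyl}-2-methyl-3-(3-methylbut-2-en-1-yl)-5-phenylcyclohex-1-en-1-yl trifluoromethanesulfonate, via lithium cyclobutanolate 17 (not isolated), via ring-opened lithium enolate 18 (not isolated), via lithium cyclohexenolate 19 (not isolated)
Conditions: LiN(SiMe3)2 (1.05 equiv), THF, −78 to 0 °C; then PhNTf2, −78 °C to rt; aq NH4Cl
Reagents that add atoms: N-phenylbis(trifluoromethanesulfonimide), O=S(=O)(N(c1ccccc1)S(=O)(=O)C(F)(F)F)C(F)(F)F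
Why: Proposed new method: deprotonation of the tertiary cyclobutanol gives alkoxide 17, whose strained C1–C4 bond breaks in a retro-aldol step because C1 leaves as the aryl-ketone enolate and C4 becomes the carbonyl of an (E)-enone (18); C1 then adds to the enone β-carbon C2, so that C1 has moved from C4 to C2 (net 1,3-shift, four- to six-membered ring), the charge ends as the C3=C4 enolate 19 and PhNTf2 fixes it as the C4 triflate. The closest known reaction types are the alkoxide-accelerated vinylcyclobutanol-to-cyclohexenol rearrangement, the retro-aldol opening of 2-acylcyclobutanols (de Mayo) and the second stage of double Michael annulations. The six-membered ring closes in the 6-endo-trig mode (C1 onto C2, with C3 and C4 inside the ring). C6 is untouched and controls the rest: a boat-like closure with phenyl exo and the lithium-bridged enolate oxygen lying over the enone (endo) should set C1 trans to C6, and the E geometry of C2=C3 then places the prenyl group at C2 cis to the aroyl group. The step needs C–C bond formation to outrun proton transfer to the doubly allylic CH2 and to C5, which the intramolecular closure and the lithium counter-ion should favour, and it needs sulfonylation of 19 only, which holds because 19 is the sole enolate left once closure is complete.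

**Step 9**
Reactants: 20 the enol triflate of step 8
Product: 22 (7-hydroxy-5-methoxy-2,2-dimethyl-2H-chromen-8-yl)[(1R,2S,6R)-3-methyl-2-(3-methylbut-2-en-1-yl)-6-phenylcyclohex-3-en-1-yl]methanone, via allyl ether of the target 21 (not isolated)
Conditions: Pd(OAc)2 (5 mol %), PPh3, HCO2H, Bu3N, DMF, 60 then 80 °C
Reagents that add atoms: none
Why: Formate reduction of the vinyl triflate by zerovalent palladium (oxidative addition, hydride transfer from formate with loss of CO2, reductive elimination) puts the vinylic hydrogen on C4 without moving the double bond, and the same catalyst ionizes the allyl aryl ether to a π-allyl complex that formate reduces to propene, freeing the hydrogen-bonded phenol; no stereocentre is touched.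

**Compound list**

1 | 2,6-dihydroxy-4-methoxybenzaldehyde | COc1cc(O)c(C=O)c(O)c1 | starting material
2 | 3-methylbut-2-enal | CC(C)=CC=O | starting material
3 | 7-hydroxy-5-methoxy-2,2-dimethyl-2H-chromene-8-carbaldehyde | COc1cc(O)c(C=O)c2c1C=CC(C)(C)O2 | intermediate
4 | 5-methoxy-2,2-dimethyl-7-(prop-2-en-1-yloxy)-2H-chromene-8-carbaldehyde | COc1cc(OCC=C)c(C=O)c2c1C=CC(C)(C)O2 | intermediate
5 | 1-bromo-3-methylbut-2-ene | CC(C)=CCBr | starting material
6 | prop-1-yn-1-ylmagnesium bromide | CC#C[Mg]Br | starting material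
7 | 6-methylhept-5-en-2-yne | CC#CCC=C(C)C | intermediate
8 | chlorobis(cyclopentadienyl)[(2E)-6-methylhepta-2,5-dien-2-yl]zirconium | Cl[Zr](C1C=CC=C1)(C1C=CC=C1)/C(C)=C/CC=C(C)C | intermediate
9 | (2E)-2-iodo-6-methylhepta-2,5-diene | I/C(C)=C/CC=C(C)C | intermediate
10 | 3-phenylcyclobutan-1-one | O=C1CC(c2ccccc2)C1 | starting material
11 | trimethyl{[(3R)-3-phenylcyclobut-1-en-1-yl]oxy}silane | C[Si](C)(C)OC1=C[C@H](c2ccccc2)C1 | intermediate
12 | lithium (3R)-3-phenylcyclobut-1-en-1-olate | [Li]OC1=C[C@H](c2ccccc2)C1 | intermediate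
13 | lithium alkoxide of (2R,3R)-2-{hydroxy[5-methoxy-2,2-dimethyl-7-(prop-2-en-1-yloxy)-2H-chromen-8-yl]methyl}-3-phenylcyclobutan-1-one (side chain trans to phenyl; both epimers at the CH–O carbon) | COc1cc(OCC=C)c(C(O[Li])[C@H]3[C@H](c4ccccc4)CC3=O)c2c1C=CC(C)(C)O2 | intermediate
14 | (6-methylhepta-2,5-dien-2-yl)lithium, lithium trans to the CH2 group (same alkene geometry as in 9) | [Li]/C(C)=C/CC=C(C)C | intermediate
15 | (1R,2R,3R)-2-{hydroxy[5-methoxy-2,2-dimethyl-7-(prop-2-en-1-yloxy)-2H-chromen-8-yl]methyl}-1-[(2E)-6-methylhepta-2,5-dien-2-yl]-3-phenylcyclobutan-1-ol (both epimers at the CH–OH carbon; expected ring epimer at C1 drawn, its epimer converges) | COc1cc(OCC=C)c(C(O)[C@H]3[C@H](c4ccccc4)C[C@]3(O)/C(C)=C/CC=C(C)C)c2c1C=CC(C)(C)O2 | intermediate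
16 | [(1S,2R,4R)-2-hydroxy-2-[(2E)-6-methylhepta-2,5-dien-2-yl]-4-phenylcyclobutyl][5-methoxy-2,2-dimethyl-7-(prop-2-en-1-yloxy)-2H-chromen-8-yl]methanone | COc1cc(OCC=C)c(C(=O)[C@H]3[C@H](c4ccccc4)C[C@]3(O)/C(C)=C/CC=C(C)C)c2c1C=CC(C)(C)O2 | intermediate
17 | lithium alkoxide of 16 | COc1cc(OCC=C)c(C(=O)[C@H]3[C@H](c4ccccc4)C[C@]3(O[Li])/C(C)=C/CC=C(C)C)c2c1C=CC(C)(C)O2 | intermediate
18 | lithium (1Z,3R,6E)-1-[5-methoxy-2,2-dimethyl-7-(prop-2-en-1-yloxy)-2H-chromen-8-yl]-6,10-dimethyl-5-oxo-3-phenylundeca-1,6,9-trien-1-olate | COc1cc(OCC=C)c(/C(O[Li])=C/[C@H](c4ccccc4)CC(=O)/C(C)=C/CC=C(C)C)c2c1C=CC(C)(C)O2 | intermediate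
19 | lithium (3S,4S,5R)-4-{[5-methoxy-2,2-dimethyl-7-(prop-2-en-1-yloxy)-2H-chromen-8-yl]carbonyl}-2-methyl-3-(3-methylbut-2-en-1-yl)-5-phenylcyclohex-1-en-1-olate | COc1cc(OCC=C)c(C(=O)[C@@H]3[C@H](CC=C(C)C)C(C)=C(O[Li])C[C@H]3c4ccccc4)c2c1C=CC(C)(C)O2 | intermediate
20 | (3S,4S,5R)-4-{[5-methoxy-2,2-dimethyl-7-(prop-2-en-1-yloxy)-2H-chromen-8-yl]carbonyl}-2-methyl-3-(3-methylbut-2-en-1-yl)-5-phenylcyclohex-1-en-1-yl trifluoromethanesulfonate | COc1cc(OCC=C)c(C(=O)[C@@H]3[C@H](CC=C(C)C)C(C)=C(OS(=O)(=O)C(F)(F)F)C[C@H]3c4ccccc4)c2c1C=CC(C)(C)O2 | intermediate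
21 | [5-methoxy-2,2-dimethyl-7-(prop-2-en-1-yloxy)-2H-chromen-8-yl][(1R,2S,6R)-3-methyl-2-(3-methylbut-2-en-1-yl)-6-phenylcyclohex-3-en-1-yl]methanone | COc1cc(OCC=C)c(C(=O)[C@@H]3[C@H](CC=C(C)C)C(C)=CC[C@H]3c4ccccc4)c2c1C=CC(C)(C)O2 | intermediate
22 | (7-hydroxy-5-methoxy-2,2-dimethyl-2H-chromen-8-yl)[(1R,2S,6R)-3-methyl-2-(3-methylbut-2-en-1-yl)-6-phenylcyclohex-3-en-1-yl]methanone | COc1cc(O)c(C(=O)[C@@H]2[C@H](CC=C(C)C)C(C)=CC[C@H]2c2ccccc2)c2c1C=CC(C)(C)O2 | target

**Totals**

Total step count: 9.
Longest linear sequence: 6 steps (steps 1, 2, 6, 7, 8, 9; the branch through steps 3 and 4 is equally long).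

**Steps most likely to fail**

1. Step 8 (bears the label). Proton transfer inside the ring-opened enolate, to the doubly allylic CH2 next to C2 or to C5, may outrun the Michael closure. Closure through the exo arrangement would erode the cis relationship of C1 and C2. Fallback, from 16 back to 20, by known reactions in two stages: 16 is opened by retro-aldol with catalytic K2CO3 in methanol at 0 °C and the 1,5-diketone (3R,6E)-1-[5-methoxy-2,2-dimethyl-7-(prop-2-en-1-yloxy)-2H-chromen-8-yl]-6,10-dimethyl-3-phenylundeca-6,9-diene-1,5-dione F1 is isolated. F1 is then deprotonated at C1 with LiN(SiMe3)2 at −78 °C, warmed so that the intramolecular Michael addition (as in the second stage of a double Michael annulation) can proceed, and the resulting enolate is trapped with PhNTf2 to give 20. This separates fragmentation from C–C bond formation, so that temperature, counter-ion and additive can be set for the closure alone.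

2. Step 5. Discrimination between the two enantiotopic α-methylene groups may be insufficient. Fallback, from 10 back to 13, auxiliary-based instead of reagent-based: 10 is condensed with 1-amino-2-(methoxymethyl)pyrrolidine (whichever antipode gives the 3R series) to the hydrazone 2-(methoxymethyl)-N-(3-phenylcyclobutylidene)pyrrolidin-1-amine F2. Metalation with LiN(iPr)2 and addition of 4 gives the β-hydroxy hydrazone, the auxiliary hydrazone of the aldol adduct F3. Two-phase hydrolysis with aqueous oxalic acid frees (2R,3R)-2-{hydroxy[5-methoxy-2,2-dimethyl-7-(prop-2-en-1-yloxy)-2H-chromen-8-yl]methyl}-3-phenylcyclobutan-1-one F4. One equivalent of LiN(SiMe3)2 at −78 °C converts F4 into 13, and step 6 continues with the addition of 14.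

3. Step 6. The lithium aldolate may revert by retro-aldol or lose its side-chain configuration, or it may quench part of the alkenyllithium by proton transfer before 1,2-addition. Fallback, from 13 back to 15, stepwise with isolation: 13 is silylated in the flask with Et3SiCl and the silyl ether (2R,3R)-2-{[5-methoxy-2,2-dimethyl-7-(prop-2-en-1-yloxy)-2H-chromen-8-yl][(triethylsilyl)oxy]methyl}-3-phenylcyclobutan-1-one F5 is isolated. The less basic organocerium reagent made from 14 and CeCl3 is added to give the tertiary alcohol (1R,2R,3R)-2-{[5-methoxy-2,2-dimethyl-7-(prop-2-en-1-yloxy)-2H-chromen-8-yl][(triethylsilyl)oxy]methyl}-1-[(2E)-6-methylhepta-2,5-dien-2-yl]-3-phenylcyclobutan-1-ol F6. Bu4NF then removes the silyl group to give 15.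

**Further compounds**

F1 | step 8 | (3R,6E)-1-[5-methoxy-2,2-dimethyl-7-(prop-2-en-1-yloxy)-2H-chromen-8-yl]-6,10-dimethyl-3-phenylundeca-6,9-diene-1,5-dione | COc1cc(OCC=C)c(C(=O)C[C@H](c4ccccc4)CC(=O)/C(C)=C/CC=C(C)C)c2c1C=CC(C)(C)O2
F2 | step 5 | 2-(methoxymethyl)-N-(3-phenylcyclobutylidene)pyrrolidin-1-amine (the SMILES of F2 and F3 omit the configuration of the auxiliary) | COCC1CCCN1N=C1CC(c2ccccc2)C1
F3 | step 5 | 1-amino-2-(methoxymethyl)pyrrolidine hydrazone of (2R,3R)-2-{hydroxy[5-methoxy-2,2-dimethyl-7-(prop-2-en-1-yloxy)-2H-chromen-8-yl]methyl}-3-phenylcyclobutan-1-one | COc1cc(OCC=C)c(C(O)[C@H]3[C@H](c4ccccc4)CC3=NN5CCCC5COC)c2c1C=CC(C)(C)O2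
F4 | step 5 | (2R,3R)-2-{hydroxy[5-methoxy-2,2-dimethyl-7-(prop-2-en-1-yloxy)-2H-chromen-8-yl]methyl}-3-phenylcyclobutan-1-one | COc1cc(OCC=C)c(C(O)[C@H]3[C@H](c4ccccc4)CC3=O)c2c1C=CC(C)(C)O2
F5 | step 6 | (2R,3R)-2-{[5-methoxy-2,2-dimethyl-7-(prop-2-en-1-yloxy)-2H-chromen-8-yl][(triethylsilyl)oxy]methyl}-3-phenylcyclobutan-1-one | COc1cc(OCC=C)c(C(O[Si](CC)(CC)CC)[C@H]3[C@H](c4ccccc4)CC3=O)c2c1C=CC(C)(C)O2
F6 | step 6 | (1R,2R,3R)-2-{[5-methoxy-2,2-dimethyl-7-(prop-2-en-1-yloxy)-2H-chromen-8-yl][(triethylsilyl)oxy]methyl}-1-[(2E)-6-methylhepta-2,5-dien-2-yl]-3-phenylcyclobutan-1-ol | COc1cc(OCC=C)c(C(O[Si](CC)(CC)CC)[C@H]3[C@H](c4ccccc4)C[C@]3(O)/C(C)=C/CC=C(C)C)c2c1C=CC(C)(C)O2
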